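Ring A of the flavone carries O1 on C8a, the allylic carbon on C8, O7 on C7 and O5 on C5: oxygen, carbon, oxygen on three adjacent carbons plus a meta oxygen, which is the pattern a vinylketene and an ynol ether lay down in one benzannulation.
Ring C is disconnected at O1–C2 (6-endo oxa-Michael closure of an o-hydroxyaryl ynone) and at C4–C4a (ortho-formylation of the C8a phenol, then phenylacetylide addition and oxidation).
Ring A is disconnected at C8a–C8 and C7–C6, with electrocyclic closure of C8a–C4a, to 3-ethoxycyclobutenone and a chiral triisopropylsilyl ynol ether.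
The ynol ether comes from a terminal 1,4-enyne, made by iridium-catalysed enantioconvergent allylic alkynylation of the racemic aryl vinyl carbinol from O-benzylvanillin; the stereocentre is set there and is a spectator afterwards.
Order of ring formation: guaiacyl and phenyl rings are bought, ring A is built in step 6, ring C is closed in step 10, then two deprotections.

Key step: step 6

Assumption: the (R)-configured ligand is taken to deliver (R)-8; the sense of induction must be checked on the first batch, and if it is opposite the (S)-ligand is used with no other change.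

Step 1
Reactants: 1 4-(benzyloxy)-3-methoxybenzaldehyde (O-benzylvanillin); 2 vinylmagnesium bromide
Product: 3 rac-1-[4-(benzyloxy)-3-methoxyphenyl]prop-2-en-1-ol
Conditions: 2 (1.2 equiv), THF, −78 → 0 °C; aq NH4Cl
Reagents that add atoms: vinylmagnesium bromide (2), C=C[Mg]Br
Why: Grignard 1,2-addition to an aromatic aldehyde; the racemate suffices because step 3 is enantioconvergent, and a benzyl ether is used because it withstands the acid of step 3 and leaves together with the ethyl ether in step 11.

Step 2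
Reactants: 4 ethynyltrimethylsilane
Product: 7 potassium trifluoro[(trimethylsilyl)ethynyl]borate, via lithium (trimethylsilyl)acetylide 5 (not isolated), via lithium alkynyltrimethoxyborate 6 (not isolated)
Conditions: n-BuLi, THF, −78 °C; B(OMe)3, −78 → −20 °C; aq KHF2, −20 °C → rt
Reagents that add atoms: trimethyl borate, COB(OC)OC; potassium hydrogen difluoride, [K+].[F-].F
Why: Standard alkynyltrifluoroborate preparation by borylation of a lithium acetylide and fluoride exchange on the ate complex, giving a crystalline, storable salt.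

Step 3
Reactants: 3 rac-1-[4-(benzyloxy)-3-methoxyphenyl]prop-2-en-1-ol; 7 potassium trifluoro[(trimethylsilyl)ethynyl]borate
Product: 8 (R)-{3-[4-(benzyloxy)-3-methoxyphenyl]pent-4-en-1-yn-1-yl}trimethylsilane
Conditions: [Ir(cod)Cl]2 (4 mol %), (R)-5-[(11bR)-dinaphtho[2,1-d:1′,2′-f][1,3,2]dioxaphosphepin-4-yl]-5H-dibenzo[b,f]azepine (16 mol %), 7 (1.5 equiv), KHF2, CF3CO2H, n-Bu4NBr (10 mol %), 1,4-dioxane, rt
Reagents that add atoms: potassium trifluoro[(trimethylsilyl)ethynyl]borate (7), [K+].F[B-](F)(F)C#C[Si](C)(C)C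
Why: Iridium-catalysed enantioconvergent allylic alkynylation in which acid-assisted ionisation of either enantiomer of 3 gives the same π-allyl iridium complex, and the chiral phosphoramidite–olefin ligand directs the alkynyltrifluoroborate to one face of the benzylic terminus, setting the stereocentre as R with branched selectivity.

Step 4
Reactants: 8 (R)-{3-[4-(benzyloxy)-3-methoxyphenyl]pent-4-en-1-yn-1-yl}trimethylsilane
Product: 9 (S)-1-(benzyloxy)-2-methoxy-4-(pent-1-en-4-yn-3-yl)benzene
Conditions: AgNO3 (10 mol %), CH2Cl2/MeOH/H2O (7:4:1), rt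
Reagents that add atoms: none
Why: Silver-catalysed protodesilylation of an alkynylsilane through a silver acetylide runs at neutral pH, so the methine C–H that is benzylic, allylic and propargylic at once is not exposed to base; the descriptor changes from R to S only because ethynyl ranks below aryl.

Step 5
Reactants: 9 (S)-1-(benzyloxy)-2-methoxy-4-(pent-1-en-4-yn-3-yl)benzene
Product: 12 (R)-{[3-(4-(benzyloxy)-3-methoxyphenyl)pent-4-en-1-yn-1-yl]oxy}tri(propan-2-yl)silane, via lithium acetylide 10 (not isolated), via lithium ynolate 11 (not isolated)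
Conditions: n-BuLi (1.05 equiv), THF, −78 °C; LiOOt-Bu (from t-BuOOH and LiN(SiMe3)2, THF, −78 °C), −78 → 0 °C; i-Pr3SiOTf, −78 → 0 °C
Reagents that add atoms: tert-butyl hydroperoxide, CC(C)(C)OO; triisopropylsilyl trifluoromethanesulfonate, CC(C)[Si](OS(=O)(=O)C(F)(F)F)(C(C)C)C(C)C
Why: Kinetic deprotonation of the sp C–H, oxygen transfer from lithium tert-butyl peroxide to the acetylide carbon and O-silylation of the ynolate by the bulky silyl triflate (acetylide oxidation route to siloxyalkynes); as acetylide and as ynolate the neighbouring methine is shielded from deprotonation because a second negative charge would sit next to the first.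

Step 6
Reactants: 12 (R)-{[3-(4-(benzyloxy)-3-methoxyphenyl)pent-4-en-1-yn-1-yl]oxy}tri(propan-2-yl)silane; 13 3-ethoxycyclobut-2-en-1-one
Product: 18 2-{(R)-1-[4-(benzyloxy)-3-methoxyphenyl]prop-2-en-1-yl}-5-ethoxy-3-{[tri(propan-2-yl)silyl]oxy}phenol, via ethoxyvinylketene 14 (not isolated), via vinylcyclobutenone 15 (not isolated), via dienylketene 16 (not isolated), via cyclohexadienone 17 (not isolated)
Conditions: 13 (1.3 equiv, added in portions), PhMe (0.4 M), 80 °C then 110 °C, sealed tube, argon
Reagents that add atoms: 3-ethoxycyclobut-2-en-1-one (13), CCOC1=CC(=O)C1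
Why: Heating opens 13 by four-electron electrocyclic cleavage to ethoxyvinylketene 14, whose carbonyl carbon is attacked by the electron-rich, side-chain-bearing carbon of ynol ether 12 in a regioselective [2+2] cycloaddition that forms C8a–C8 and C7–C6 and gives cyclobutenone 15. Compound 15 reopens by a second four-electron electrocyclic step to dienylketene 16, which closes ring A by six-electron electrocyclization (ketene carbon C8a onto the terminal methylene C4a), and enolisation of dienone 17 gives phenol 18. This is the Danheiser benzannulation of a cyclobutenone with a siloxyalkyne, and pairing a 3-alkoxycyclobutenone with an ynol ether is precedented by the formation of 3,5-dialkoxyphenols from ketene and alkoxyacetylenes. No stereocentre is created in the product (the transiently stereogenic ring carbon of 15 becomes aromatic), and the neutral, reagent-free conditions should leave the doubly benzylic, allylic C–H untouched. The step needs regioselectivity only, which the polarisation of the ynol ether secures: the free hydroxyl ends on C8a, the silyl ether on C7 and the ethyl ether on C5, so ring C can later close in one sense only. The terminal alkene should not compete because unactivated alkenes add to ketenes far more slowly than ynol ethers do.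

Step 7
Reactants: 18 2-{(R)-1-[4-(benzyloxy)-3-methoxyphenyl]prop-2-en-1-yl}-5-ethoxy-3-{[tri(propan-2-yl)silyl]oxy}phenol
Product: 20 3-{(R)-1-[4-(benzyloxy)-3-methoxyphenyl]prop-2-en-1-yl}-6-ethoxy-2-hydroxy-4-{[tri(propan-2-yl)silyl]oxy}benzaldehyde, via salicyl alcohol 19 (not isolated)
Conditions: MgCl2 (2.5 equiv), Et3N (5 equiv), (CH2O)n (7 equiv), MeCN, reflux; cold 1 M HCl work-up
Reagents that add atoms: paraformaldehyde (as formaldehyde), C=O
Why: Magnesium-mediated ortho-formylation (Casnati–Skattebøl): the magnesium phenoxide delivers formaldehyde to the only free ortho carbon, C4a, and the benzylic alkoxide is oxidised by a second formaldehyde through hydride transfer, while the para carbon C6 is not reached by the chelated reagent.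

Step 8
Reactants: 20 3-{(R)-1-[4-(benzyloxy)-3-methoxyphenyl]prop-2-en-1-yl}-6-ethoxy-2-hydroxy-4-{[tri(propan-2-yl)silyl]oxy}benzaldehyde; 21 phenylacetylene
Product: 23 1-[3-{(R)-1-[4-(benzyloxy)-3-methoxyphenyl]prop-2-en-1-yl}-6-ethoxy-2-hydroxy-4-{[tri(propan-2-yl)silyl]oxy}phenyl]-3-phenylprop-2-yn-1-ol (both carbinol epimers), via lithium phenylacetylide 22 (not isolated)
Conditions: 21 (2.6 equiv), n-BuLi (2.5 equiv), THF, −78 °C; then 20, −78 → 0 °C; aq NH4Cl; product used crude
Reagents that add atoms: phenylacetylene (21), C#Cc1ccccc1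
Why: Acetylide 1,2-addition to an aldehyde, in which the first equivalent only deprotonates the phenol and the second adds to the lithium phenoxide-aldehyde; the carbinol configuration is irrelevant because step 9 removes it.

Step 9
Reactants: 23 the propargylic alcohol of step 8
Product: 24 1-[3-{(R)-1-[4-(benzyloxy)-3-methoxyphenyl]prop-2-en-1-yl}-6-ethoxy-2-hydroxy-4-{[tri(propan-2-yl)silyl]oxy}phenyl]-3-phenylprop-2-yn-1-one
Conditions: MnO2 (activated, 15 equiv), CH2Cl2, rt
Reagents that add atoms: none
Why: Heterogeneous MnO2 oxidation is selective for benzylic-propargylic alcohols and should leave the phenol, the terminal alkene and the silyl ether alone.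

Step 10
Reactants: 24 the o-hydroxyaryl ynone of step 9
Product: 25 8-{(R)-1-[4-(benzyloxy)-3-methoxyphenyl]prop-2-en-1-yl}-5-ethoxy-2-phenyl-7-{[tri(propan-2-yl)silyl]oxy}-4H-chromen-4-one
Conditions: DMAP (20 mol %), DMF, rt
Reagents that add atoms: none
Why: Intramolecular oxa-Michael addition of the C8a hydroxyl to the ynone closes ring C in the 6-endo-dig mode, and nucleophilic catalysis by DMAP steers the closure to the flavone and away from the 5-exo aurone that carbonate bases can give.

Step 11
Reactants: 25 the protected flavone of step 10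
Product: 26 5-hydroxy-8-[(R)-1-(4-hydroxy-3-methoxyphenyl)prop-2-en-1-yl]-2-phenyl-7-{[tri(propan-2-yl)silyl]oxy}-4H-chromen-4-one
Conditions: BCl3 (4 equiv), C6HMe5 (5 equiv), CH2Cl2, −78 → 0 °C; H2O quench at 0 °C, NaHCO3 wash
Reagents that add atoms: none
Why: Boron trichloride held between the C4 carbonyl and O5 cleaves the peri ethyl ether by chelation-assisted dealkylation and also removes the benzyl ether, whose cation is caught by pentamethylbenzene before it can alkylate ring A or the alkene, while the non-chelated guaiacyl methyl ether should survive at this temperature; any loss of the silyl ether here leads directly to the target.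

Step 12
Reactants: 26 the 7-O-silyl flavone of step 11
Product: 27 5,7-dihydroxy-8-[(R)-1-(4-hydroxy-3-methoxyphenyl)prop-2-en-1-yl]-2-phenyl-4H-chromen-4-one (target)
Conditions: n-Bu4NF (1.2 equiv), AcOH (1.5 equiv), THF, 0 °C
Reagents that add atoms: none
Why: Fluoride cleavage of an aryl silyl ether, fast here because O7 is vinylogously conjugated with the C4 carbonyl, with acetic acid buffering the phenoxides so that the diaryl allyl methine is not exposed to basic fluoride.

Compound list
1 | 4-(benzyloxy)-3-methoxybenzaldehyde | COc1cc(C=O)ccc1OCc1ccccc1 | starting material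
2 | vinylmagnesium bromide | C=C[Mg]Br | starting material
3 | rac-1-[4-(benzyloxy)-3-methoxyphenyl]prop-2-en-1-ol | C=CC(O)c1ccc(OCc2ccccc2)c(OC)c1 | intermediate
4 | ethynyltrimethylsilane | C#C[Si](C)(C)C | starting material
5 | lithium (trimethylsilyl)acetylide (not isolated) | [Li]C#C[Si](C)(C)C | intermediate
6 | lithium trimethoxy[(trimethylsilyl)ethynyl]borate (not isolated) | [Li+].CO[B-](OC)(OC)C#C[Si](C)(C)C | intermediate
7 | potassium trifluoro[(trimethylsilyl)ethynyl]borate | [K+].F[B-](F)(F)C#C[Si](C)(C)C | intermediate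
8 | (R)-{3-[4-(benzyloxy)-3-methoxyphenyl]pent-4-en-1-yn-1-yl}trimethylsilane | C=C[C@H](c1ccc(OCc2ccccc2)c(OC)c1)C#C[Si](C)(C)C | intermediate
9 | (S)-1-(benzyloxy)-2-methoxy-4-(pent-1-en-4-yn-3-yl)benzene | C=C[C@H](c1ccc(OCc2ccccc2)c(OC)c1)C#C | intermediate
10 | lithium acetylide of 9 (not isolated) | C=C[C@H](c1ccc(OCc2ccccc2)c(OC)c1)C#C[Li] | intermediate
11 | lithium ynolate from 10 (not isolated) | C=C[C@H](c1ccc(OCc2ccccc2)c(OC)c1)C#CO[Li] | intermediate
12 | (R)-{[3-(4-(benzyloxy)-3-methoxyphenyl)pent-4-en-1-yn-1-yl]oxy}tri(propan-2-yl)silane | C=C[C@H](c1ccc(OCc2ccccc2)c(OC)c1)C#CO[Si](C(C)C)(C(C)C)C(C)C | intermediate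
13 | 3-ethoxycyclobut-2-en-1-one | CCOC1=CC(=O)C1 | starting material
14 | 3-ethoxybuta-1,3-dien-1-one (ethoxyvinylketene, not isolated) | C=C(OCC)C=C=O | intermediate
15 | 4-(1-ethoxyethenyl)-2-(1-arylallyl)-3-(triisopropylsilyloxy)cyclobut-2-en-1-one, side-chain stereocentre unchanged, ring carbon C4 as a mixture (not isolated) | C=C[C@H](c1ccc(OCc2ccccc2)c(OC)c1)C1=C(O[Si](C(C)C)(C(C)C)C(C)C)C(C(=C)OCC)C1=O | intermediate
16 | dienylketene with the ketene and ethoxyvinyl groups cis on the central double bond (not isolated) | C=C[C@H](c1ccc(OCc2ccccc2)c(OC)c1)C(=C=O)/C(O[Si](C(C)C)(C(C)C)C(C)C)=C\C(=C)OCC | intermediate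
17 | 5-ethoxy-2-(1-arylallyl)-3-(triisopropylsilyloxy)cyclohexa-2,4-dien-1-one (not isolated) | C=C[C@H](c1ccc(OCc2ccccc2)c(OC)c1)C1=C(O[Si](C(C)C)(C(C)C)C(C)C)C=C(OCC)CC1=O | intermediate
18 | 2-{(R)-1-[4-(benzyloxy)-3-methoxyphenyl]prop-2-en-1-yl}-5-ethoxy-3-{[tri(propan-2-yl)silyl]oxy}phenol | C=C[C@H](c1ccc(OCc2ccccc2)c(OC)c1)c1c(O)cc(OCC)cc1O[Si](C(C)C)(C(C)C)C(C)C | intermediate
19 | 6-(hydroxymethyl) derivative of 18 (salicyl alcohol, as its magnesium salt, not isolated) | C=C[C@H](c1ccc(OCc2ccccc2)c(OC)c1)c1c(O)c(CO)c(OCC)cc1O[Si](C(C)C)(C(C)C)C(C)C | intermediate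
20 | 3-{(R)-1-[4-(benzyloxy)-3-methoxyphenyl]prop-2-en-1-yl}-6-ethoxy-2-hydroxy-4-{[tri(propan-2-yl)silyl]oxy}benzaldehyde | C=C[C@H](c1ccc(OCc2ccccc2)c(OC)c1)c1c(O)c(C=O)c(OCC)cc1O[Si](C(C)C)(C(C)C)C(C)C | intermediate
21 | phenylacetylene | C#Cc1ccccc1 | starting material
22 | lithium phenylacetylide (not isolated) | [Li]C#Cc1ccccc1 | intermediate
23 | 1-[3-{(R)-1-[4-(benzyloxy)-3-methoxyphenyl]prop-2-en-1-yl}-6-ethoxy-2-hydroxy-4-{[tri(propan-2-yl)silyl]oxy}phenyl]-3-phenylprop-2-yn-1-ol, both carbinol epimers | C=C[C@H](c1ccc(OCc2ccccc2)c(OC)c1)c1c(O)c(C(O)C#Cc2ccccc2)c(OCC)cc1O[Si](C(C)C)(C(C)C)C(C)C | intermediate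
24 | 1-[3-{(R)-1-[4-(benzyloxy)-3-methoxyphenyl]prop-2-en-1-yl}-6-ethoxy-2-hydroxy-4-{[tri(propan-2-yl)silyl]oxy}phenyl]-3-phenylprop-2-yn-1-one | C=C[C@H](c1ccc(OCc2ccccc2)c(OC)c1)c1c(O)c(C(=O)C#Cc2ccccc2)c(OCC)cc1O[Si](C(C)C)(C(C)C)C(C)C | intermediate
25 | 8-{(R)-1-[4-(benzyloxy)-3-methoxyphenyl]prop-2-en-1-yl}-5-ethoxy-2-phenyl-7-{[tri(propan-2-yl)silyl]oxy}-4H-chromen-4-one | C=C[C@H](c1ccc(OCc2ccccc2)c(OC)c1)c1c(O[Si](C(C)C)(C(C)C)C(C)C)cc(OCC)c2c(=O)cc(-c3ccccc3)oc12 | intermediate
26 | 5-hydroxy-8-[(R)-1-(4-hydroxy-3-methoxyphenyl)prop-2-en-1-yl]-2-phenyl-7-{[tri(propan-2-yl)silyl]oxy}-4H-chromen-4-one | C=C[C@H](c1ccc(O)c(OC)c1)c1c(O[Si](C(C)C)(C(C)C)C(C)C)cc(O)c2c(=O)cc(-c3ccccc3)oc12 | intermediate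
27 | 5,7-dihydroxy-8-[(R)-1-(4-hydroxy-3-methoxyphenyl)prop-2-en-1-yl]-2-phenyl-4H-chromen-4-one | C=C[C@H](c1ccc(O)c(OC)c1)c1c(O)cc(O)c2c(=O)cc(-c3ccccc3)oc12 | target

Total step count: 12. Longest linear sequence: 11 steps (steps 1 and 3 to 12, from aldehyde 1); step 2 is a one-step side branch.

Steps most likely to fail

Step 5. While the terminal alkyne, and later the silyl ynol ether, sit beside lithium bases, the benzylic, allylic and propargylic methine may be deprotonated, leading to racemisation or a proton shift to a conjugated vinylallene. The fallback masks the alkene so that the methine is no longer allylic; it sets out from 8 and comes back at 18. Enyne 8 is hydroborated at the terminal alkene with 9-BBN and oxidised with NaBO3·4H2O to (R)-3-[4-(benzyloxy)-3-methoxyphenyl]-5-(trimethylsilyl)pent-4-yn-1-ol F1. The alcohol is converted with PhSSPh and n-Bu3P into (R)-{3-[4-(benzyloxy)-3-methoxyphenyl]-5-(phenylsulfanyl)pent-1-yn-1-yl}trimethylsilane F2. K2CO3 in MeOH, harmless once the alkene is gone, removes the silyl group to give (S)-1-(benzyloxy)-2-methoxy-4-[5-(phenylsulfanyl)pent-1-yn-3-yl]benzene F3. Acetylide oxidation and silylation as in step 5 then give the sulfide-bearing siloxyalkyne F4. Benzannulation with 13 as in step 6 gives 2-{(R)-1-[4-(benzyloxy)-3-methoxyphenyl]-3-(phenylsulfanyl)propyl}-5-ethoxy-3-{[tri(propan-2-yl)silyl]oxy}phenol F5. NaIO4 in MeOH/H2O oxidises the sulfide to the sulfoxide F6, and thermal syn-elimination (xylene, 135 °C, CaCO3, P(OMe)3 as sulfenic acid trap) regenerates the vinyl group and returns phenol 18.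

Step 6. Ring opening of the vinylogous ester 13 may be slower than thermal decay of the ynol ether, or the ketene may acylate the product phenol once the ynol ether is depleted. The fallback generates the same ketene at room temperature by a photochemical Wolff rearrangement; it sets out from 12 and comes back at 18. Ethyl vinyl ether is lithiated with t-BuLi to 1-ethoxyvinyllithium F7, which is acylated with N-methoxy-N-methylacetamide to 3-ethoxybut-3-en-2-one F8. Its lithium enolate (LiN(SiMe3)2, −78 °C) is trifluoroacetylated with CF3CO2CH2CF3 to 5-ethoxy-1,1,1-trifluorohex-5-ene-2,4-dione F9, and diazo transfer with MsN3, Et3N and H2O in MeCN gives 1-diazo-3-ethoxybut-3-en-2-one F10. Irradiation of F10 with 12 in CH2Cl2 at room temperature forms ketene 14, which is trapped as cyclobutenone 15; brief warming to 80 °C completes ring opening and electrocyclization to 18.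

Step 3. The electron-rich carbinol may ionise under the acid promoter without the metal and be captured directly by the trifluoroborate, which would erode enantiopurity and give the linear isomer; the nucleophile may also lose its silyl group. The fallback is a copper-catalysed enantioselective SN2′ substitution; it sets out from 1 and comes back at 8. Horner–Wadsworth–Emmons olefination of 1 (triethyl phosphonoacetate, LiCl, DBU, MeCN) gives ethyl (E)-3-[4-(benzyloxy)-3-methoxyphenyl]prop-2-enoate F11. Reduction with i-Bu2AlH gives (E)-3-[4-(benzyloxy)-3-methoxyphenyl]prop-2-en-1-ol F12, and (EtO)2P(O)Cl with Et3N and DMAP gives the diethyl allylic phosphate F13. Bis(2-methylpropyl)[(trimethylsilyl)ethynyl]aluminium F14 is made from 4 and i-Bu2AlH with catalytic Et3N. It is added to F13 in THF at −30 °C with a catalyst formed from CuCl2·2H2O and an enantiopure sulfonate-bearing imidazolinium salt (N-heterocyclic carbene precursor), which should deliver the branched enyne 8.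

Further compounds
F1 | step 5 | (R)-3-[4-(benzyloxy)-3-methoxyphenyl]-5-(trimethylsilyl)pent-4-yn-1-ol | OCC[C@H](c1ccc(OCc2ccccc2)c(OC)c1)C#C[Si](C)(C)C
F2 | step 5 | (R)-{3-[4-(benzyloxy)-3-methoxyphenyl]-5-(phenylsulfanyl)pent-1-yn-1-yl}trimethylsilane | c1ccc(cc1)SCC[C@H](c1ccc(OCc2ccccc2)c(OC)c1)C#C[Si](C)(C)C
F3 | step 5 | (S)-1-(benzyloxy)-2-methoxy-4-[5-(phenylsulfanyl)pent-1-yn-3-yl]benzene | c1ccc(cc1)SCC[C@H](c1ccc(OCc2ccccc2)c(OC)c1)C#C
F4 | step 5 | (R)-{[3-(4-(benzyloxy)-3-methoxyphenyl)-5-(phenylsulfanyl)pent-1-yn-1-yl]oxy}tri(propan-2-yl)silane | c1ccc(cc1)SCC[C@H](c1ccc(OCc2ccccc2)c(OC)c1)C#CO[Si](C(C)C)(C(C)C)C(C)C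
F5 | step 5 | 2-{(R)-1-[4-(benzyloxy)-3-methoxyphenyl]-3-(phenylsulfanyl)propyl}-5-ethoxy-3-{[tri(propan-2-yl)silyl]oxy}phenol | c1ccc(cc1)SCC[C@H](c1ccc(OCc2ccccc2)c(OC)c1)c1c(O)cc(OCC)cc1O[Si](C(C)C)(C(C)C)C(C)C
F6 | step 5 | 2-{(R)-1-[4-(benzyloxy)-3-methoxyphenyl]-3-(phenylsulfinyl)propyl}-5-ethoxy-3-{[tri(propan-2-yl)silyl]oxy}phenol, both sulfur epimers | O=S(c1ccccc1)CC[C@H](c1ccc(OCc2ccccc2)c(OC)c1)c1c(O)cc(OCC)cc1O[Si](C(C)C)(C(C)C)C(C)C
F7 | step 6 | 1-ethoxyvinyllithium | [Li]C(=C)OCC
F8 | step 6 | 3-ethoxybut-3-en-2-one | CC(=O)C(=C)OCC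
F9 | step 6 | 5-ethoxy-1,1,1-trifluorohex-5-ene-2,4-dione | C=C(OCC)C(=O)CC(=O)C(F)(F)F
F10 | step 6 | 1-diazo-3-ethoxybut-3-en-2-one | C=C(OCC)C(=O)C=[N+]=[N-]
F11 | step 3 | ethyl (E)-3-[4-(benzyloxy)-3-methoxyphenyl]prop-2-enoate | CCOC(=O)/C=C/c1ccc(OCc2ccccc2)c(OC)c1
F12 | step 3 | (E)-3-[4-(benzyloxy)-3-methoxyphenyl]prop-2-en-1-ol | OC/C=C/c1ccc(OCc2ccccc2)c(OC)c1
F13 | step 3 | diethyl (E)-3-[4-(benzyloxy)-3-methoxyphenyl]prop-2-en-1-yl phosphate | CCOP(=O)(OCC)OC/C=C/c1ccc(OCc2ccccc2)c(OC)c1
F14 | step 3 | bis(2-methylpropyl)[(trimethylsilyl)ethynyl]aluminium | CC(C)C[Al](CC(C)C)C#C[Si](C)(C)C
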